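# Proposed total synthesis of CNP0154468.1 by Nozaki–Hiyama–Kishi closure of the C5–C6 bond

## Analysis of the target

- Target 28 is a germacranolide: a cyclodeca-1(10),4-diene (C1–C10) with an α-methylene-γ-butyrolactone fused across C6/C7 (lactone oxygen on C6; C11, C12 and exocyclic C13 on C7), a carboxylic acid C14 on C10, a methyl C15 on C4 and angelate esters on C8 and C9.
- Both ring alkenes are trisubstituted and ring-cis: C4=C5 is Z, and in C1=C10 the chain carbon C2 is cis to C9 and trans to the carboxyl (formally E).
- The four stereocentres are contiguous (6R,7S,8S,9S). On the ring O6 is α, C11 β, O8 β and O9 α, so C6/C7 are trans (trans-fused lactone), C7/C8 cis and C8/C9 trans, the last pair being a threo diol of the L-threitol type.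
- Sensitive groups are the exocyclic enoate of the lactone (Michael acceptor), the allylic C6–O lactone bond, the two Z-configured angelates (easily isomerised to tiglates) and the free acrylic acid.
- The difficulty is a ten-membered ring with two cis double bonds, four adjacent stereocentres, and a late acylation of a hindered diol next to a Michael acceptor.
- The strategy rests on C6 being an allylic carbinol carbon lying between C5 of the Z C4=C5 alkene and the branched C7. The C5–C6 bond and the C6 centre can therefore be made together from a C5 alkenyl-metal and a C6 aldehyde, with everything else prepared in an open chain.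

## Retrosynthetic reasoning

**End game (28 back to 19).** Acid 28 is taken back to its tert-butyl ester 27, so that the carboxyl is masked until the last step. The two angelates of 27 are removed next, to diol 24 and angelic acid 25, because Z-enoates of this kind do not survive enolate or strongly nucleophilic chemistry and must go on late. Diol 24 comes from acetonide 23; the acetonide keeps O8 tied up while the lactone is built, so O8 cannot compete with O6 for C12. The exocyclic methylene C13 of 23 is cut back through Mannich base 21 to the saturated lactone 20, and the O6–C12 bond of 20 is opened to hydroxy ester 19.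

**Ring closure (19 back to 17, C5–C6).** This is the only ring bond whose formation also creates a needed stereocentre and needs nothing but an aldehyde and an alkenyl iodide, both inert to the esters and the acetonide. The alternatives are worse: closure at C1=C10 by olefination would put a base next to the β-oxygenated C9, and C2–C3 is an unactivated sp3–sp3 bond. In 17 both alkene geometries and C7–C9 are already fixed, so the forward reaction only has to close the ring and set C6. A chromium-mediated, nickel-catalysed alkenyl addition does this without base, which the epimerisable, β-oxygenated aldehyde requires.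

**C6–C7 (17 back to 14).** The aldehyde carbon C6 is removed from C7, giving the Z-enoate 14 and a one-carbon nitronate donor; nitro ester 15 is the link, and its CH2NO2 group is already at the aldehyde oxidation level. A vinyl–copper reagent would be the more obvious C6 donor, but organocopper reagents add to γ-oxygenated enoates anti to the oxygen, which here gives the C7 epimer. The vinyl group would also have to be cleaved later in the presence of the iodoalkene. The base-promoted nitronate addition goes syn to the γ-oxygen, which is the sense required, and needs no alkene cleavage.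

**C7=C11 (14 back to 11).** The C7=C11 bond is cut to aldehyde 13 and a stabilised two-carbon ylide (C11, C12). Aldehyde 13 comes from alcohol 12 and silyl ether 11, which gains the orthogonal protection needed while the other chain end is built.

**C1=C10 (11 back to 5 and 10).** The trisubstituted enoate is cut at the double bond into phosphonoacetate 5 (C10 nucleophile carrying C14) and aldehyde 10 (C1–C5 with the Z-iodoalkene). This puts the vinyl iodide into the molecule by an ionic olefination, so it never meets an organometallic reagent. It also places the thermodynamically preferred geometry (C2 trans to the ester) where it is wanted. The forward step has to tolerate the β-oxygen at C9.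

**C10–C14 and C10–P (5 back to 1).** Phosphonoacetate 5 is cut at C10–C14 to phosphonate 4 and an alkoxycarbonyl electrophile, and 4 at C10–P to iodide 3. Iodide 3 comes from monosilyl ether 2 and the C2-symmetric diol 1, which supplies C7–C10 with C8 and C9 in the correct absolute configuration.

**C2–C3 (10 back to 6).** Aldehyde 10 is cut at C2–C3 into allylic bromide 7 and a cyanomethyl anion (C1, C2), with nitrile 8 as the link. Bromide 7 comes from alcohol 6, in which the Z-iodoalkene is already in place.

## Alternatives that were turned down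

**Alternative 1: furan–glyoxylate photocycloaddition.**
- Disconnection and key step: C7–C8 and the C6–O bond are made together by irradiating furan A1 with the chiral glyoxylate A2 (the enantiomer that furnishes the required configuration at C7 and C8). This Paternò–Büchi reaction gives the exo oxetane A3, whose ring carbons are C6, C7, C8, C11 and C12 and whose ester carbon is C9.
- For: one step from two trivial partners sets C7 and C8 in the required relative sense, since the exo ester places C11 and O8 cis on the later ring. It delivers C6 as an acetal at the aldehyde oxidation level, and the furan oxygen is already the lactone oxygen.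
- Against: the absolute configuration depends only on the facial bias of an auxiliary in an excited-state reaction. C9 arrives as an ester carbon, so the C9 stereocentre and the whole C10/C1–C5 unit must still be added with control. The strained oxetane acetal must be opened selectively. The ten-membered ring is not addressed, so a macrocyclisation of the kind in step 14 would still be needed.
- Comparison: for the C6–C8/C11–C12 portion the alternative is shorter, and its relative control at C7/C8 in a rigid bicycle is at least as secure as the Michael addition of step 12. The chosen route offers C8 and C9 from the chiral pool in fixed absolute configuration, no late creation of C9, and ring formation in the key step itself.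

**Alternative 2: Eschenmoser–Tanabe fragmentation.**
- Disconnection and key step: C1 and C6 are joined retrosynthetically, so the enynone A5 arises from the bicyclic epoxy ketone A4. Its sulfonylhydrazone, formed in situ under mild acid, fragments: C1–C6 breaks and the C1≡C10 alkyne and the C6 ketone appear.
- For: the ring comes from two six-membered rings without high dilution. The Z geometry of C4=C5 is inherited from the six-membered ring, and the C6 ketone allows C6 to be set by reduction.
- Against: the alkyne sits where the target needs a trisubstituted acrylate. C14 must be added to C10 and hydrogen to C1 in a syn sense and with the right regiochemistry, on a strained cyclodecenyne that also holds an enone. The C6 reduction must give the α-alcohol. A4, with three stereocentres and a ring-fusion epoxide, is itself a long synthesis.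
- Comparison: as a ring-forming event the fragmentation is more reliable than a macrocyclisation, and the alternative is stronger there. The chosen route instead installs C14 and the C1=C10 geometry by an open-chain olefination, where they are easy to control, and leaves only C6 to the ring closure.

**Alternative 3: Grob fragmentation.**
- Disconnection and key step: C4 and C9 are joined retrosynthetically, giving the cis-decalin A6. A hindered alkoxide base deprotonates the C9 tertiary alcohol, the C4–C9 bond breaks against the C5 sulfonate, and the ten-membered ketone A7 forms with the C4=C5 alkene.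
- For: the alkene geometry follows stereospecifically from the antiperiplanar arrangement, the lactone and the C10 ester are already present, and no dilution is needed.
- Against: C9 emerges as a ketone between the oxygenated C8 and the C10 acrylate. It must be reduced 1,2-selectively to the 9α-alcohol, and C8 is now an epimerisable α-carbon under strongly basic conditions that also meet a lactone. A6 needs three stereocentres (C4, C5, C9) that are built only to be destroyed.
- Comparison: the alternative is stronger in how it controls the C4=C5 geometry and in avoiding a macrocyclisation. In the chosen route that geometry is simply bought with 6, and C9 is never a carbonyl.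

Key step: step 14

## Route

Remark: germacrane numbering (C1–C10 ring, C11–C13 lactone carbons, C14 on C10, C15 on C4) is used for all intermediates, open-chain ones included; 1, 6 and 25 are taken as purchased.

Step 1
Reactants: 1 (4S,5S)-2,2-dimethyl-1,3-dioxolane-4,5-dimethanol
Product: 2 [(4S,5S)-5-({[tert-butyl(dimethyl)silyl]oxy}methyl)-2,2-dimethyl-1,3-dioxolan-4-yl]methanol
Conditions: NaH (1.0 equiv), THF, 0 °C; TBSCl (1.0 equiv), rt
Reagents that add atoms: tert-butyldimethylsilyl chloride, CC(C)(C)[Si](C)(C)Cl
Why: Monosilylation of a C2-symmetric diol through its monosodium alkoxide; the two hydroxyls are equivalent, so either may react, and the free CH2OH becomes C10 while the silylated one becomes C7.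

Step 2
Reactants: 2 [(4S,5S)-5-({[tert-butyl(dimethyl)silyl]oxy}methyl)-2,2-dimethyl-1,3-dioxolan-4-yl]methanol
Product: 3 tert-butyl{[(4S,5R)-5-(iodomethyl)-2,2-dimethyl-1,3-dioxolan-4-yl]methoxy}dimethylsilane
Conditions: I2, PPh3, imidazole, CH2Cl2, 0 °C to rt
Reagents that add atoms: iodine, II
Why: Appel-type iodination of a primary alcohol under neutral conditions that leave the silyl ether and the acetonide untouched; no stereocentre is involved.

Step 3
Reactants: 3 tert-butyl{[(4S,5R)-5-(iodomethyl)-2,2-dimethyl-1,3-dioxolan-4-yl]methoxy}dimethylsilane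
Product: 4 diisopropyl {[(4R,5S)-5-({[tert-butyl(dimethyl)silyl]oxy}methyl)-2,2-dimethyl-1,3-dioxolan-4-yl]methyl}phosphonate
Conditions: P(OiPr)3 (neat), 150 °C, 2-iodopropane distilled off
Reagents that add atoms: triisopropyl phosphite, CC(C)OP(OC(C)C)OC(C)C
Why: Michaelis–Arbuzov reaction of a primary iodide; the isopropyl phosphite gives a sluggish alkyl iodide by-product and later a more E-selective olefination reagent.

Step 4
Reactants: 4 diisopropyl {[(4R,5S)-5-({[tert-butyl(dimethyl)silyl]oxy}methyl)-2,2-dimethyl-1,3-dioxolan-4-yl]methyl}phosphonate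
Product: 5 tert-butyl 2-[(4R,5S)-5-({[tert-butyl(dimethyl)silyl]oxy}methyl)-2,2-dimethyl-1,3-dioxolan-4-yl]-2-(diisopropoxyphosphoryl)acetate (both C10 epimers)
Conditions: LiN(iPr)2 (2.2 equiv), THF, −78 °C; Boc2O (1.1 equiv), −78 to −40 °C; aq. NH4Cl
Reagents that add atoms: di-tert-butyl dicarbonate, CC(C)(C)OC(=O)OC(=O)OC(C)(C)C
Why: C-Acylation of an α-lithiated alkylphosphonate, the standard entry to 2-phosphonoalkanoates; the second equivalent of base deprotonates the more acidic product and stops over-acylation, and at −78 °C the carbanion should not expel the β-oxygen at C9, as with other β-alkoxy phosphonate and sulfone anions.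

Step 5
Reactants: 6 (Z)-3-iodo-2-methylprop-2-en-1-ol
Product: 7 (Z)-3-bromo-1-iodo-2-methylprop-1-ene
Conditions: CBr4, PPh3, CH2Cl2, 0 °C
Reagents that add atoms: tetrabromomethane, BrC(Br)(Br)Br
Why: Appel bromination of a primary allylic alcohol without allylic transposition; the Z-iodoalkene is not touched.

Step 6
Reactants: 7 (Z)-3-bromo-1-iodo-2-methylprop-1-ene
Product: 8 (Z)-5-iodo-4-methylpent-4-enenitrile
Conditions: MeCN (3.2 equiv), LiN(iPr)2 (3.0 equiv), THF, −78 °C; then 7
Reagents that add atoms: acetonitrile, CC#N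
Why: SN2 alkylation of the cyanomethyl anion by an allylic bromide, which forms C2–C3; the excess of anion suppresses dialkylation, and the absence of free amide base or alkyllithium protects the alkenyl iodide.

Step 7
Reactants: 8 (Z)-5-iodo-4-methylpent-4-enenitrile
Product: 10 (Z)-5-iodo-4-methylpent-4-enal, via aluminoimine 9 (not isolated)
Conditions: iBu2AlH (1.1 equiv), CH2Cl2, −78 °C; aq. potassium sodium tartrate, rt
Reagents that add atoms: water, O
Why: Partial reduction of a nitrile stops at the N-metalated imine 9, which is hydrolysed to the aldehyde on work-up; the alkenyl iodide is inert to the hydride at −78 °C.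

Step 8
Reactants: 5 tert-butyl 2-[(4R,5S)-5-({[tert-butyl(dimethyl)silyl]oxy}methyl)-2,2-dimethyl-1,3-dioxolan-4-yl]-2-(diisopropoxyphosphoryl)acetate; 10 (Z)-5-iodo-4-methylpent-4-enal
Product: 11 tert-butyl (2E,6Z)-2-[(4S,5S)-5-({[tert-butyl(dimethyl)silyl]oxy}methyl)-2,2-dimethyl-1,3-dioxolan-4-yl]-7-iodo-6-methylhepta-2,6-dienoate
Conditions: KOtBu (1.05 equiv), THF, −78 °C; then 10, −78 to 0 °C
Reagents that add atoms: none
Why: Horner–Wadsworth–Emmons olefination of an α-substituted phosphonoacetate with an unbranched aldehyde; reversible addition and elimination through the less crowded oxaphosphetane should place C2 trans to the ester (C1=C10 as in the target), helped by the bulky isopropyl phosphonate esters, and the doubly stabilised anion has little driving force to lose the C9 oxygen.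

Step 9
Reactants: 11 tert-butyl (2E,6Z)-2-[(4S,5S)-5-({[tert-butyl(dimethyl)silyl]oxy}methyl)-2,2-dimethyl-1,3-dioxolan-4-yl]-7-iodo-6-methylhepta-2,6-dienoate
Product: 12 tert-butyl (2E,6Z)-2-[(4S,5S)-5-(hydroxymethyl)-2,2-dimethyl-1,3-dioxolan-4-yl]-7-iodo-6-methylhepta-2,6-dienoate
Conditions: Bu4NF, AcOH (1:1), THF, 0 °C to rt
Reagents that add atoms: none
Why: Fluoride cleavage of a primary silyl ether; the acetic acid buffer keeps the C7 alkoxide from adding to the enoate at C1.

Step 10
Reactants: 12 tert-butyl (2E,6Z)-2-[(4S,5S)-5-(hydroxymethyl)-2,2-dimethyl-1,3-dioxolan-4-yl]-7-iodo-6-methylhepta-2,6-dienoate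
Product: 13 tert-butyl (2E,6Z)-2-[(4S,5R)-5-formyl-2,2-dimethyl-1,3-dioxolan-4-yl]-7-iodo-6-methylhepta-2,6-dienoate
Conditions: Dess–Martin periodinane, NaHCO3, CH2Cl2, 0 °C to rt; used crude
Reagents that add atoms: none
Why: Neutral oxidation of a primary alcohol to the α-alkoxy aldehyde; the trans-dioxolane is the more stable arrangement, so C8 is not at risk of epimerisation.

Step 11
Reactants: 13 tert-butyl (2E,6Z)-2-[(4S,5R)-5-formyl-2,2-dimethyl-1,3-dioxolan-4-yl]-7-iodo-6-methylhepta-2,6-dienoate
Product: 14 tert-butyl (2E,6Z)-7-iodo-2-{(4S,5S)-5-[(1Z)-3-methoxy-3-oxoprop-1-en-1-yl]-2,2-dimethyl-1,3-dioxolan-4-yl}-6-methylhepta-2,6-dienoate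
Conditions: Ph3P=CHCO2Me, MeOH, 0 °C
Reagents that add atoms: methyl (triphenylphosphoranylidene)acetate, COC(=O)C=P(c1ccccc1)(c1ccccc1)c1ccccc1
Why: Wittig reaction of a stabilised ylide; with α-alkoxy aldehydes in methanol this reaction favours the Z-enoate, the geometry that gives the higher facial selectivity in step 12, and the minor E isomer is removed by chromatography.

Step 12
Reactants: 14 tert-butyl (2E,6Z)-7-iodo-2-{(4S,5S)-5-[(1Z)-3-methoxy-3-oxoprop-1-en-1-yl]-2,2-dimethyl-1,3-dioxolan-4-yl}-6-methylhepta-2,6-dienoate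
Product: 15 tert-butyl (2E,6Z)-7-iodo-2-{(4S,5S)-5-[(2S)-4-methoxy-1-nitro-4-oxobutan-2-yl]-2,2-dimethyl-1,3-dioxolan-4-yl}-6-methylhepta-2,6-dienoate
Conditions: MeNO2 (10 equiv), Bu4NF (0.3 equiv), THF, 0 °C
Reagents that add atoms: nitromethane, C[N+](=O)[O-]
Why: Base-promoted Michael addition of a nitronate, which sets C7: allylic 1,3-strain holds C8–H in the plane of the Z-enoate and the uncomplexed nitronate attacks C7 anti to the C8–C9 bond with O8 outside, the syn sense known for nitroalkane additions to γ,δ-dioxolanyl enoates and opposite to that of organocopper reagents; the α-branched trisubstituted tert-butyl enoate is a much poorer acceptor and should not react.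

Step 13
Reactants: 15 tert-butyl (2E,6Z)-7-iodo-2-{(4S,5S)-5-[(2S)-4-methoxy-1-nitro-4-oxobutan-2-yl]-2,2-dimethyl-1,3-dioxolan-4-yl}-6-methylhepta-2,6-dienoate
Product: 17 tert-butyl (2E,6Z)-7-iodo-2-{(4S,5S)-5-[(2R)-4-methoxy-1,4-dioxobutan-2-yl]-2,2-dimethyl-1,3-dioxolan-4-yl}-6-methylhepta-2,6-dienoate, via sodium nitronate 16 (not isolated)
Conditions: NaOMe (1.1 equiv), MeOH, 0 °C; then aq. TiCl3 (4 equiv), NH4OAc (pH about 6), 0 °C to rt
Reagents that add atoms: water, O
Why: Reductive Nef reaction: the nitronate 16 is reduced by trivalent titanium to the imine, which hydrolyses to the C6 aldehyde in the buffered medium; the near-neutral pH spares the acetonide and the tert-butyl ester and avoids the base that would epimerise C7 or eliminate O8 (the descriptor at C7 changes only because of ligand priorities).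

Step 14
Reactants: 17 tert-butyl (2E,6Z)-7-iodo-2-{(4S,5S)-5-[(2R)-4-methoxy-1,4-dioxobutan-2-yl]-2,2-dimethyl-1,3-dioxolan-4-yl}-6-methylhepta-2,6-dienoate
Product: 19 tert-butyl (1(10)E,4Z,6R,7S,8S,9S)-6-hydroxy-8,9-(isopropylidenedioxy)-12-methoxy-12-oxo-13-norgermacra-1(10),4-dien-14-oate, via alkenylchromium dichloride 18 (not isolated)
Conditions: CrCl2 (10 equiv), NiCl2 (0.1 equiv), degassed DMSO, rt, 17 added over 12 h (final 0.003 M)
Reagents that add atoms: none
Why: Intramolecular Nozaki–Hiyama–Kishi reaction: divalent chromium reduces NiCl2 to zerovalent nickel, which inserts into the C5–I bond with retention of the Z geometry; transmetalation gives the trivalent alkenylchromium species 18, which adds to the C6 aldehyde, and the C6–O–Cr bond is hydrolysed on work-up. The closest known reaction type is the chromium-mediated, nickel-catalysed cyclisation of iodoalkenyl aldehydes to medium-ring allylic alcohols, ten-membered ones included. The ten-membered carbocycle closes by attack on the carbonyl carbon in the exo mode (10-exo-trig), forming C5–C6. The new centre C6 is controlled by C7 in the Felkin–Anh sense: C8, the largest substituent on C7, lies anti to the incoming C5 and attack passes C7–H, which gives 6R with C5 trans to C8 on the later lactone. That anti C5–C6–C7–C8 torsion is also the one the trans-lactone-fused ring needs, so ring strain and acyclic control should point the same way. The step needs ring closure to win over intermolecular coupling, which slow addition at high dilution and the two cis alkenes and trans-dioxolane (they turn the chain ends toward each other) should secure. It also needs chemoselectivity for the aldehyde over three esters, which the organochromium reagent provides, and freedom from epimerisation at C7 or loss of O8, which the non-basic medium provides.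

Step 15
Reactants: 19 tert-butyl (1(10)E,4Z,6R,7S,8S,9S)-6-hydroxy-8,9-(isopropylidenedioxy)-12-methoxy-12-oxo-13-norgermacra-1(10),4-dien-14-oate
Product: 20 tert-butyl (1(10)E,4Z,6R,7S,8S,9S)-8,9-(isopropylidenedioxy)-13-norgermacra-1(10),4-dien-12,6-olid-14-oate
Conditions: pyridinium p-toluenesulfonate (0.2 equiv), toluene, 50 °C
Reagents that add atoms: none
Why: Lactonisation of a γ-hydroxy ester to the five-membered trans-fused lactone; the weak acid is chosen because the allylic C6 alcohol would ionise under stronger acid, and O8 is blocked by the acetonide so only O6 can close onto C12.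

Step 16
Reactants: 20 tert-butyl (1(10)E,4Z,6R,7S,8S,9S)-8,9-(isopropylidenedioxy)-13-norgermacra-1(10),4-dien-12,6-olid-14-oate
Product: 21 tert-butyl (1(10)E,4Z,6R,7S,8S,9S)-11-[(dimethylamino)methyl]-8,9-(isopropylidenedioxy)-13-norgermacra-1(10),4-dien-12,6-olid-14-oate (C11 epimers)
Conditions: LiN(SiMe3)2 (1.1 equiv), THF, −78 °C; CH2=NMe2+ I−, −78 to 0 °C
Reagents that add atoms: N,N-dimethylmethyleneiminium iodide, C=[N+](C)C.[I-]
Why: Mannich aminomethylation at C11 after deprotonation of the lactone; C7 carries no leaving group, so β-elimination is not possible, and the silylamide is too weak to deprotonate C2 of the tert-butyl enoate.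

Step 17
Reactants: 21 tert-butyl (1(10)E,4Z,6R,7S,8S,9S)-11-[(dimethylamino)methyl]-8,9-(isopropylidenedioxy)-13-norgermacra-1(10),4-dien-12,6-olid-14-oate
Product: 23 tert-butyl (1(10)E,4Z,6R,7S,8S,9S)-8,9-(isopropylidenedioxy)germacra-1(10),4,11(13)-trien-12,6-olid-14-oate, via trimethylammonium iodide 22 (not isolated)
Conditions: MeI (excess), THF, rt; then aq. NaHCO3, CH2Cl2, rt
Reagents that add atoms: none
Why: Quaternisation of the amine and E1cB loss of trimethylamine give the exocyclic C11=C13 double bond under conditions too mild to touch the other esters.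

Step 18
Reactants: 23 tert-butyl (1(10)E,4Z,6R,7S,8S,9S)-8,9-(isopropylidenedioxy)germacra-1(10),4,11(13)-trien-12,6-olid-14-oate
Product: 24 tert-butyl (1(10)E,4Z,6R,7R,8S,9S)-8,9-dihydroxygermacra-1(10),4,11(13)-trien-12,6-olid-14-oate
Conditions: AcOH–H2O (4:1), 40 °C
Reagents that add atoms: none
Why: Hydrolysis of a strained trans-fused dioxolane in aqueous acetic acid, which is too weak to cleave the tert-butyl ester or to ionise the allylic lactone.

Step 19
Reactants: 24 tert-butyl (1(10)E,4Z,6R,7R,8S,9S)-8,9-dihydroxygermacra-1(10),4,11(13)-trien-12,6-olid-14-oate; 25 angelic acid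
Product: 27 tert-butyl (1(10)E,4Z,6R,7S,8S,9S)-8,9-bis{[(2Z)-2-methylbut-2-enoyl]oxy}germacra-1(10),4,11(13)-trien-12,6-olid-14-oate, via angelic 2,4,6-trichlorobenzoic anhydride 26 (not isolated)
Conditions: 25 (6 equiv), 2,4,6-trichlorobenzoyl chloride (6 equiv), Et3N (7 equiv), toluene, rt; then 24, 75 °C
Reagents that add atoms: none
Why: Yamaguchi-type esterification through the mixed anhydride 26, run without a nucleophilic catalyst because such catalysts turn angelates into tiglates; the hindered aroyl carbonyl directs both hydroxyls to the angeloyl carbon.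

Step 20
Reactants: 27 tert-butyl (1(10)E,4Z,6R,7S,8S,9S)-8,9-bis{[(2Z)-2-methylbut-2-enoyl]oxy}germacra-1(10),4,11(13)-trien-12,6-olid-14-oate
Product: 28 (1(10)E,4Z,6R,7S,8S,9S)-8,9-bis{[(2Z)-2-methylbut-2-enoyl]oxy}germacra-1(10),4,11(13)-trien-12,6-olid-14-oic acid
Conditions: CF3CO2H–CH2Cl2 (1:4), 0 °C, short reaction time
Reagents that add atoms: none
Why: Acidolysis of the tert-butyl ester with loss of 2-methylpropene; it is run cold and briefly because the allylic C6–O bond and the angelates are the other acid-sensitive sites.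

## Compound list

1 | (4S,5S)-2,2-dimethyl-1,3-dioxolane-4,5-dimethanol (2,3-O-isopropylidene-L-threitol) | OC[C@@H]1OC(C)(C)O[C@H]1CO | starting material
2 | [(4S,5S)-5-({[tert-butyl(dimethyl)silyl]oxy}methyl)-2,2-dimethyl-1,3-dioxolan-4-yl]methanol | OC[C@@H]1OC(C)(C)O[C@H]1CO[Si](C)(C)C(C)(C)C | intermediate
3 | tert-butyl{[(4S,5R)-5-(iodomethyl)-2,2-dimethyl-1,3-dioxolan-4-yl]methoxy}dimethylsilane | IC[C@@H]1OC(C)(C)O[C@H]1CO[Si](C)(C)C(C)(C)C | intermediate
4 | diisopropyl {[(4R,5S)-5-({[tert-butyl(dimethyl)silyl]oxy}methyl)-2,2-dimethyl-1,3-dioxolan-4-yl]methyl}phosphonate | CC(C)OP(=O)(OC(C)C)C[C@@H]1OC(C)(C)O[C@H]1CO[Si](C)(C)C(C)(C)C | intermediate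
5 | tert-butyl 2-[(4R,5S)-5-({[tert-butyl(dimethyl)silyl]oxy}methyl)-2,2-dimethyl-1,3-dioxolan-4-yl]-2-(diisopropoxyphosphoryl)acetate (both C10 epimers) | CC(C)OP(=O)(OC(C)C)C(C(=O)OC(C)(C)C)[C@@H]1OC(C)(C)O[C@H]1CO[Si](C)(C)C(C)(C)C | intermediate
6 | (Z)-3-iodo-2-methylprop-2-en-1-ol | OC/C(C)=C\I | starting material
7 | (Z)-3-bromo-1-iodo-2-methylprop-1-ene | BrC/C(C)=C\I | intermediate
8 | (Z)-5-iodo-4-methylpent-4-enenitrile | N#CCC/C(C)=C\I | intermediate
9 | (Z)-N-(diisobutylalumanyl)-5-iodo-4-methylpent-4-en-1-imine | CC(C)C[Al](CC(C)C)N=CCC/C(C)=C\I | intermediate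
10 | (Z)-5-iodo-4-methylpent-4-enal | O=CCC/C(C)=C\I | intermediate
11 | tert-butyl (2E,6Z)-2-[(4S,5S)-5-({[tert-butyl(dimethyl)silyl]oxy}methyl)-2,2-dimethyl-1,3-dioxolan-4-yl]-7-iodo-6-methylhepta-2,6-dienoate | I/C=C(/C)CC/C=C(/C(=O)OC(C)(C)C)[C@@H]1OC(C)(C)O[C@H]1CO[Si](C)(C)C(C)(C)C | intermediate
12 | tert-butyl (2E,6Z)-2-[(4S,5S)-5-(hydroxymethyl)-2,2-dimethyl-1,3-dioxolan-4-yl]-7-iodo-6-methylhepta-2,6-dienoate | I/C=C(/C)CC/C=C(/C(=O)OC(C)(C)C)[C@@H]1OC(C)(C)O[C@H]1CO | intermediate
13 | tert-butyl (2E,6Z)-2-[(4S,5R)-5-formyl-2,2-dimethyl-1,3-dioxolan-4-yl]-7-iodo-6-methylhepta-2,6-dienoate | I/C=C(/C)CC/C=C(/C(=O)OC(C)(C)C)[C@@H]1OC(C)(C)O[C@H]1C=O | intermediate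
14 | tert-butyl (2E,6Z)-7-iodo-2-{(4S,5S)-5-[(1Z)-3-methoxy-3-oxoprop-1-en-1-yl]-2,2-dimethyl-1,3-dioxolan-4-yl}-6-methylhepta-2,6-dienoate | I/C=C(/C)CC/C=C(/C(=O)OC(C)(C)C)[C@@H]1OC(C)(C)O[C@H]1/C=C\C(=O)OC | intermediate
15 | tert-butyl (2E,6Z)-7-iodo-2-{(4S,5S)-5-[(2S)-4-methoxy-1-nitro-4-oxobutan-2-yl]-2,2-dimethyl-1,3-dioxolan-4-yl}-6-methylhepta-2,6-dienoate | I/C=C(/C)CC/C=C(/C(=O)OC(C)(C)C)[C@@H]1OC(C)(C)O[C@H]1[C@@H](CC(=O)OC)C[N+](=O)[O-] | intermediate
16 | sodium nitronate of 15 | I/C=C(/C)CC/C=C(/C(=O)OC(C)(C)C)[C@@H]1OC(C)(C)O[C@H]1[C@@H](CC(=O)OC)C=[N+]([O-])[O-].[Na+] | intermediate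
17 | tert-butyl (2E,6Z)-7-iodo-2-{(4S,5S)-5-[(2R)-4-methoxy-1,4-dioxobutan-2-yl]-2,2-dimethyl-1,3-dioxolan-4-yl}-6-methylhepta-2,6-dienoate | I/C=C(/C)CC/C=C(/C(=O)OC(C)(C)C)[C@@H]1OC(C)(C)O[C@H]1[C@@H](CC(=O)OC)C=O | intermediate
18 | alkenylchromium dichloride from 17 (CrCl2 in place of iodine at C5, Z retained) | Cl[Cr](Cl)/C=C(/C)CC/C=C(/C(=O)OC(C)(C)C)[C@@H]1OC(C)(C)O[C@H]1[C@@H](CC(=O)OC)C=O | intermediate
19 | tert-butyl (1(10)E,4Z,6R,7S,8S,9S)-6-hydroxy-8,9-(isopropylidenedioxy)-12-methoxy-12-oxo-13-norgermacra-1(10),4-dien-14-oate | COC(=O)C[C@H]1[C@H](O)/C=C(/C)CC/C=C(/C(=O)OC(C)(C)C)[C@@H]2OC(C)(C)O[C@@H]12 | intermediate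
20 | tert-butyl (1(10)E,4Z,6R,7S,8S,9S)-8,9-(isopropylidenedioxy)-13-norgermacra-1(10),4-dien-12,6-olid-14-oate | C1C(=O)O[C@@H]2/C=C(/C)CC/C=C(/C(=O)OC(C)(C)C)[C@@H]3OC(C)(C)O[C@H]3[C@@H]12 | intermediate
21 | tert-butyl (1(10)E,4Z,6R,7S,8S,9S)-11-[(dimethylamino)methyl]-8,9-(isopropylidenedioxy)-13-norgermacra-1(10),4-dien-12,6-olid-14-oate (C11 epimers) | CN(C)CC1C(=O)O[C@@H]2/C=C(/C)CC/C=C(/C(=O)OC(C)(C)C)[C@@H]3OC(C)(C)O[C@H]3[C@@H]12 | intermediate
22 | trimethylammonium iodide of 21 | C[N+](C)(C)CC1C(=O)O[C@@H]2/C=C(/C)CC/C=C(/C(=O)OC(C)(C)C)[C@@H]3OC(C)(C)O[C@H]3[C@@H]12.[I-] | intermediate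
23 | tert-butyl (1(10)E,4Z,6R,7S,8S,9S)-8,9-(isopropylidenedioxy)germacra-1(10),4,11(13)-trien-12,6-olid-14-oate | C=C1C(=O)O[C@@H]2/C=C(/C)CC/C=C(/C(=O)OC(C)(C)C)[C@@H]3OC(C)(C)O[C@H]3[C@@H]12 | intermediate
24 | tert-butyl (1(10)E,4Z,6R,7R,8S,9S)-8,9-dihydroxygermacra-1(10),4,11(13)-trien-12,6-olid-14-oate | C=C1C(=O)O[C@@H]2/C=C(/C)CC/C=C(/C(=O)OC(C)(C)C)[C@H](O)[C@@H](O)[C@@H]12 | intermediate
25 | angelic acid, (Z)-2-methylbut-2-enoic acid | C/C=C(/C)C(=O)O | starting material
26 | angelic 2,4,6-trichlorobenzoic anhydride | C/C=C(/C)C(=O)OC(=O)c1c(Cl)cc(Cl)cc1Cl | intermediate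
27 | tert-butyl (1(10)E,4Z,6R,7S,8S,9S)-8,9-bis{[(2Z)-2-methylbut-2-enoyl]oxy}germacra-1(10),4,11(13)-trien-12,6-olid-14-oate | C=C1C(=O)O[C@@H]2/C=C(/C)CC/C=C(/C(=O)OC(C)(C)C)[C@H](OC(=O)/C(C)=C\C)[C@@H](OC(=O)/C(C)=C\C)[C@@H]12 | intermediate
28 | (1(10)E,4Z,6R,7S,8S,9S)-8,9-bis{[(2Z)-2-methylbut-2-enoyl]oxy}germacra-1(10),4,11(13)-trien-12,6-olid-14-oic acid | C=C1C(=O)O[C@@H]2/C=C(/C)CC/C=C(/C(=O)O)[C@H](OC(=O)/C(C)=C\C)[C@@H](OC(=O)/C(C)=C\C)[C@@H]12 | target

## Step count and least certain steps

Total: 20 steps. Longest linear sequence: 17 steps (steps 1–4 and 8–20, from 1 to 28); the branch from 6 to 10 is three steps.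

**Step 14 (key step).** Two things may go wrong. Ring closure may lose to intermolecular coupling or to simple reduction of the C–I bond, because the ten-membered transition state is strained. Facial selectivity at C6 may be poor, because the ring constraints or coordination of chromium to O8 can override the Felkin–Anh preference. If addition gives mainly the C6 epimer, tert-butyl (1(10)E,4Z,6S,7S,8S,9S)-6-hydroxy-8,9-(isopropylidenedioxy)-12-methoxy-12-oxo-13-norgermacra-1(10),4-dien-14-oate F1, the centre is corrected instead of being re-made. The fallback sets out from 17, which is cyclised as before to F1. Saponification of the methyl ester (LiOH, aq. THF; the tert-butyl ester survives) gives the corresponding 6S hydroxy acid F2. Mitsunobu lactonisation (PPh3, diisopropyl azodicarboxylate, toluene) closes the five-membered lactone with inversion at C6 and comes back to the route at 20.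

**Step 8.** The E-selectivity may erode because the substituent on C10 is a branched dioxolanyl carbon, and some of the phosphonate anion may be lost by β-elimination of the C9 oxygen. The fallback forms the trisubstituted alkene by metathesis instead of olefination and sets out from 5 and 10. Phosphonoacetate 5 is condensed with formaldehyde (aq. CH2O, K2CO3), where no geometry arises, to give the acrylate tert-butyl 2-[(4S,5S)-5-({[tert-butyl(dimethyl)silyl]oxy}methyl)-2,2-dimethyl-1,3-dioxolan-4-yl]prop-2-enoate F3. Aldehyde 10 is methylenated (Ph3PCH3Br, KOtBu, THF) to (Z)-1-iodo-2-methylhexa-1,5-diene F4. Cross-metathesis of F3 with excess F4 (second-generation Hoveyda–Grubbs catalyst, CH2Cl2, 40 °C) is a known way to E-configured 2-substituted alk-2-enoates and comes back at 11. The trisubstituted iodoalkene is too hindered to enter the metathesis.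

**Step 12.** The face selectivity at C7 may be low or reversed, and the product nitronate may add to C1 of the tert-butyl enoate in a ring-forming Michael reaction if the base is left too long. The fallback exchanges donor and acceptor, so that the anti preference of a metal enolate works for the required configuration. It sets out from 13. A Henry reaction with nitromethane (catalytic Et3N) gives the nitro alcohol tert-butyl (2E,6Z)-2-[(4S,5S)-5-(1-hydroxy-2-nitroethyl)-2,2-dimethyl-1,3-dioxolan-4-yl]-7-iodo-6-methylhepta-2,6-dienoate F5. Dehydration (MsCl, Et3N) gives the nitroalkene tert-butyl (2E,6Z)-7-iodo-6-methyl-2-{(4S,5S)-2,2-dimethyl-5-[(E)-2-nitroethenyl]-1,3-dioxolan-4-yl}hepta-2,6-dienoate F6. Conjugate addition of the separately prepared Reformatsky reagent BrZnCH2CO2Me (THF, −20 °C), anti to the C8–O bond, comes back at 15.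

**Step 13.** The reduction may stop at the oxime, C7 may epimerise through imine–enamine equilibration, and O8 may be lost by β-elimination if the medium drifts basic. The fallback divides the task into a reduction and a separate exchange and sets out from 15. SnCl2, PhSH and Et3N reduce the nitro group to the aldoxime, tert-butyl (2E,6Z)-2-{(4S,5S)-5-[(2S)-1-(hydroxyimino)-4-methoxy-4-oxobutan-2-yl]-2,2-dimethyl-1,3-dioxolan-4-yl}-7-iodo-6-methylhepta-2,6-dienoate F7. Transoximation with aqueous glyoxylic acid (NaOAc buffer, rt) releases the aldehyde and comes back at 17.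

**Step 19.** The angeloyl groups may isomerise to tigloyl groups during activation, the second hindered hydroxyl may acylate incompletely, and the lactone may migrate from O6 to the free O8 in the basic medium. The fallback creates the Z double bonds after the ester bonds are in place and sets out from 24. Both hydroxyls are acylated with 2-[bis(2,2,2-trifluoroethoxy)phosphoryl]propanoic acid (N,N'-diisopropylcarbodiimide, catalytic 4-(dimethylamino)pyridine), a small and unhindered acyl donor, to give the bis(phosphonopropionate) of 24, F8. A double Z-selective Still–Gennari olefination with acetaldehyde (KN(SiMe3)2, 18-crown-6, THF, −78 °C) forms both angelates and comes back at 27. The phosphonate C–H is the most acidic site, so the amide base should not attack the methylene lactone.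

**Step 20.** The allylic C6–O bond may ionise or C4=C5 may be protonated in trifluoroacetic acid, and the angelates may isomerise under protic acid. The fallback leaves protic acid out and cleaves the ester by silyl transfer under buffered conditions; it sets out from 27. Me3SiOTf and 2,6-lutidine (CH2Cl2, 0 °C) expel 2-methylpropene and give the trimethylsilyl ester of 28, F9. Water hydrolyses F9 on work-up and comes back at 28.

## Further compounds

F1 | step 14 | tert-butyl (1(10)E,4Z,6S,7S,8S,9S)-6-hydroxy-8,9-(isopropylidenedioxy)-12-methoxy-12-oxo-13-norgermacra-1(10),4-dien-14-oate (C6 epimer of 19) | COC(=O)C[C@H]1[C@@H](O)/C=C(/C)CC/C=C(/C(=O)OC(C)(C)C)[C@@H]2OC(C)(C)O[C@@H]12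
F2 | step 14 | (1(10)E,4Z,6S,7S,8S,9S)-14-tert-butoxy-6-hydroxy-8,9-(isopropylidenedioxy)-14-oxo-13-norgermacra-1(10),4-dien-12-oic acid | OC(=O)C[C@H]1[C@@H](O)/C=C(/C)CC/C=C(/C(=O)OC(C)(C)C)[C@@H]2OC(C)(C)O[C@@H]12
F3 | step 8 | tert-butyl 2-[(4S,5S)-5-({[tert-butyl(dimethyl)silyl]oxy}methyl)-2,2-dimethyl-1,3-dioxolan-4-yl]prop-2-enoate | C=C(C(=O)OC(C)(C)C)[C@@H]1OC(C)(C)O[C@H]1CO[Si](C)(C)C(C)(C)C
F4 | step 8 | (Z)-1-iodo-2-methylhexa-1,5-diene | C=CCC/C(C)=C\I
F5 | step 12 | tert-butyl (2E,6Z)-2-[(4S,5S)-5-(1-hydroxy-2-nitroethyl)-2,2-dimethyl-1,3-dioxolan-4-yl]-7-iodo-6-methylhepta-2,6-dienoate (carbinol epimers) | I/C=C(/C)CC/C=C(/C(=O)OC(C)(C)C)[C@@H]1OC(C)(C)O[C@H]1C(O)C[N+](=O)[O-]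
F6 | step 12 | tert-butyl (2E,6Z)-7-iodo-6-methyl-2-{(4S,5S)-2,2-dimethyl-5-[(E)-2-nitroethenyl]-1,3-dioxolan-4-yl}hepta-2,6-dienoate | I/C=C(/C)CC/C=C(/C(=O)OC(C)(C)C)[C@@H]1OC(C)(C)O[C@H]1/C=C/[N+](=O)[O-]
F7 | step 13 | tert-butyl (2E,6Z)-2-{(4S,5S)-5-[(2S)-1-(hydroxyimino)-4-methoxy-4-oxobutan-2-yl]-2,2-dimethyl-1,3-dioxolan-4-yl}-7-iodo-6-methylhepta-2,6-dienoate | I/C=C(/C)CC/C=C(/C(=O)OC(C)(C)C)[C@@H]1OC(C)(C)O[C@H]1[C@@H](CC(=O)OC)C=NO
F8 | step 19 | tert-butyl (1(10)E,4Z,6R,7S,8S,9S)-8,9-bis({2-[bis(2,2,2-trifluoroethoxy)phosphoryl]propanoyl}oxy)germacra-1(10),4,11(13)-trien-12,6-olid-14-oate | C=C1C(=O)O[C@@H]2/C=C(/C)CC/C=C(/C(=O)OC(C)(C)C)[C@H](OC(=O)C(C)P(=O)(OCC(F)(F)F)OCC(F)(F)F)[C@@H](OC(=O)C(C)P(=O)(OCC(F)(F)F)OCC(F)(F)F)[C@@H]12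
F9 | step 20 | trimethylsilyl (1(10)E,4Z,6R,7S,8S,9S)-8,9-bis{[(2Z)-2-methylbut-2-enoyl]oxy}germacra-1(10),4,11(13)-trien-12,6-olid-14-oate | C=C1C(=O)O[C@@H]2/C=C(/C)CC/C=C(/C(=O)O[Si](C)(C)C)[C@H](OC(=O)/C(C)=C\C)[C@@H](OC(=O)/C(C)=C\C)[C@@H]12
A1 | alternative 1 | furan | c1ccoc1
A2 | alternative 1 | 8-phenylmenthyl glyoxylate (configuration of the auxiliary not encoded in the SMILES of A2 or A3) | O=CC(=O)OC1CC(C)CCC1C(C)(C)c1ccccc1
A3 | alternative 1 | exo photoadduct, 8-phenylmenthyl 2,7-dioxabicyclo[3.2.0]hept-3-ene-6-carboxylate | O=C(OC1CC(C)CCC1C(C)(C)c1ccccc1)[C@H]2O[C@@H]3OC=C[C@H]23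
A4 | alternative 2 | bicyclic C1–C6 epoxy C10 ketone with C4=C5, C7 methyl acetate arm and C8/C9 silyl ethers (epoxide face at C1/C6 left open) | COC(=O)C[C@@H]1[C@H](O[Si](C)(C)C(C)(C)C)[C@@H](O[Si](C)(C)C(C)(C)C)C(=O)C23OC12C=C(C)CC3
A5 | alternative 2 | ten-membered C6 ketone with ring-cis C4=C5, C1≡C10 alkyne, C7 methyl acetate arm and C8/C9 silyl ethers | COC(=O)C[C@H]1C(=O)/C=C(/C)CCC#C[C@H](O[Si](C)(C)C(C)(C)C)[C@H]1O[Si](C)(C)C(C)(C)C
A6 | alternative 3 | cis-decalin with C4–C9 bond, C9 tertiary alcohol, C5 mesylate, C10 tert-butyl ester, C8 4-methoxybenzyl ether and saturated lactone (C4, C5 and C9 left open) | C1C(=O)O[C@@H]2C(OS(C)(=O)=O)C3(C)CCC=C(C(=O)OC(C)(C)C)C3(O)[C@@H](OCc4ccc(OC)cc4)[C@@H]12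
A7 | alternative 3 | ten-membered C9 ketone with C1=C10 tert-butyl ester, ring-cis C4=C5, C8 4-methoxybenzyl ether and saturated lactone | C1C(=O)O[C@@H]2/C=C(/C)CC/C=C(/C(=O)OC(C)(C)C)C(=O)[C@@H](OCc3ccc(OC)cc3)[C@@H]12
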